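**Retrosynthetic overview**

- The strategy rests on ring C. C2–C3(OMe)–C4 is the three-carbon chain of an α-methoxy aroylacetate. O1 and C4a are the oxygen and the single free ortho carbon of a ring A phenol whose other three oxygens are etherified.
- Cutting C4–C4a and O1–C2 (thermal Mentzer annulation) gives 3,5-bis(benzyloxy)-2-methoxyphenol and ethyl 3-[4-(benzyloxy)phenyl]-2-methoxy-3-oxopropanoate. Rings A and B come from the starting materials; ring C is the only ring formed.
- The phenol is made from 2,4,6-trihydroxybenzaldehyde: dibenzylation, acetal mask on the third oxygen, Baeyer–Villiger oxidation, methylation, unmasking. The ketoester is made from ethyl methoxyacetate and 4-(benzyloxy)benzoyl chloride.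
- The prenyl ether is installed last (hydrogenolysis, 7-O-pivalate, Mitsunobu etherification, ester cleavage), because it would not survive the annulation temperature.

Key step: step 8

Remark on the chemistry: the prenyl group is taken from 3-methylbut-2-en-1-ol (prenol) and not from the bromide, because the etherification is run as a Mitsunobu reaction. The target has no stereocentre, and the racemic α-carbon of the ketoester becomes sp2 C3.

**Route**

Step 1
Reactants: 1 2,4,6-trihydroxybenzaldehyde
Product: 2 2,4-bis(benzyloxy)-6-hydroxybenzaldehyde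
Conditions: BnBr (2.05 equiv), K2CO3 (2.1 equiv), DMF, 0 °C to rt
Reagents that add atoms: benzyl bromide, BrCc1ccccc1
Why: Williamson etherification under acidity control, in which the 4-OH and one ortho OH are alkylated and the remaining hydroxyl, hydrogen-bonded to the formyl group, should be left when only two equivalents of halide are offered.

Step 2
Reactants: 2 2,4-bis(benzyloxy)-6-hydroxybenzaldehyde
Product: 4 2,4-bis(benzyloxy)-6-(methoxymethoxy)benzaldehyde, via sodium 3,5-bis(benzyloxy)-2-formylphenolate 3 (not isolated)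
Conditions: NaH (1.2 equiv), DMF, 0 °C; MOMCl (1.3 equiv), 0 °C to rt
Reagents that add atoms: chloromethyl methyl ether, COCCl
Why: Williamson-type O-alkylation after irreversible deprotonation, which breaks the chelate; an acetal is chosen as the mask because it cannot migrate to the neighbouring oxygen that step 3 creates.

Step 3
Reactants: 4 2,4-bis(benzyloxy)-6-(methoxymethoxy)benzaldehyde
Product: 6 2,4-bis(benzyloxy)-6-(methoxymethoxy)phenol, via aryl formate 5 (not isolated)
Conditions: mCPBA (1.2 equiv), CH2Cl2, 0 °C to rt; aq. NaHCO3 wash; then K2CO3 (0.2 equiv), MeOH, rt, under argon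
Reagents that add atoms: 3-chloroperoxybenzoic acid (mCPBA), O=C(OO)c1cccc(Cl)c1
Why: Baeyer–Villiger (Dakin-type) oxidation, in which the electron-rich trialkoxyaryl group migrates in the Criegee adduct to give the aryl formate, which mild methanolysis cleaves without touching the benzyl or acetal ethers.

Step 4
Reactants: 6 2,4-bis(benzyloxy)-6-(methoxymethoxy)phenol
Product: 7 1,5-bis(benzyloxy)-2-methoxy-3-(methoxymethoxy)benzene
Conditions: MeI (1.5 equiv), K2CO3 (1.5 equiv), DMF, rt
Reagents that add atoms: iodomethane, CI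
Why: Williamson methylation of the only free phenol, which fixes the future 8-methoxy group and protects the oxidation-sensitive trialkoxyphenol.

Step 5
Reactants: 7 1,5-bis(benzyloxy)-2-methoxy-3-(methoxymethoxy)benzene
Product: 8 3,5-bis(benzyloxy)-2-methoxyphenol
Conditions: conc. HCl (cat.), MeOH, 50 °C
Reagents that add atoms: none
Why: Acid-catalysed acetal exchange with methanol removes the methoxymethyl group, while benzyl and methyl aryl ethers are inert to dilute acid.

Step 6
Reactants: 9 4-(benzyloxy)benzoic acid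
Product: 10 4-(benzyloxy)benzoyl chloride
Conditions: (COCl)2 (1.3 equiv), DMF (cat.), CH2Cl2, 0 °C to rt; concentrate
Reagents that add atoms: oxalyl chloride, O=C(Cl)C(=O)Cl
Why: Vilsmeier-catalysed acid chloride formation, with only gaseous by-products, so the crude chloride can be used directly.

Step 7
Reactants: 10 4-(benzyloxy)benzoyl chloride; 11 ethyl methoxyacetate
Product: 14 racemic ethyl 3-[4-(benzyloxy)phenyl]-2-methoxy-3-oxopropanoate, via lithium enolate of ethyl methoxyacetate 12 (not isolated), via lithium enolate of the ketoester 13 (not isolated)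
Conditions: 11 (2.1 equiv), LiN(i-Pr)2 (2.1 equiv), THF, −78 °C; then 10 (1.0 equiv), −78 to −40 °C; 1 M HCl quench
Reagents that add atoms: none
Why: Crossed Claisen-type C-acylation of a preformed lithium ester enolate by an acid chloride, in which the second equivalent of enolate deprotonates the more acidic ketoester as it forms and so prevents double acylation; the α-carbon is formed racemic, which does not matter.

Step 8
Reactants: 8 3,5-bis(benzyloxy)-2-methoxyphenol; 14 racemic ethyl 3-[4-(benzyloxy)phenyl]-2-methoxy-3-oxopropanoate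
Product: 19 5,7-bis(benzyloxy)-2-[4-(benzyloxy)phenyl]-3,8-dimethoxychromen-4-one, via ketene 15 (not isolated), via aryl ester 16 (not isolated), via diketone 17 (not isolated), via hemiketal 18 (not isolated)
Conditions: 8 (1.0 equiv), 14 (2.0 equiv, in two portions), Ph2O, 230–240 °C, N2 sweep to remove EtOH and H2O, 2–3 h
Reagents that add atoms: none
Why: Mentzer (thermal Simonis-type) chromone synthesis: above about 200 °C the enol of 14 expels ethanol to give aroyl(methoxy)ketene 15, which adds reversibly to the phenol oxygen of 8 (aryl ester 16 returns the ketene at this temperature) and irreversibly to the ring carbon ortho to it, giving the 2-hydroxyaryl 1,3-diketone 17 with the new C4–C4a bond. Ring C then closes by 6-exo-trig attack of the phenolic oxygen (O1) on the aryl ketone carbonyl (C2) to give hemiketal 18, and loss of water across C2–C3 gives the pyranone with the new O1–C2 bond. The closest known reaction type is the thermal condensation of phloroglucinol ethers with aroylacetates and α-substituted aroylacetates to give flavones. No stereocentre is created, since the racemic α-carbon of 14 ends as sp2 C3 and the hemiketal centres of 18 are lost on dehydration. Three selectivities are needed: ortho over para C-acylation, expected because the ortho carbon is reached from the neighbouring phenol oxygen and only the ortho adduct is drained by cyclodehydration, whereas the para carbon lies between two benzyloxy groups; chromone over coumarin, expected because without acid the arene does not attack the ketone carbonyl (Pechmann mode); and the 8-methoxy orientation, fixed because 8 has one free hydroxyl flanked by the methoxy-bearing carbon and the one reactive CH. Benzyl ethers tolerate the temperature, which is why ring B carries benzyl and not prenyl at this stage.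

Step 9
Reactants: 19 5,7-bis(benzyloxy)-2-[4-(benzyloxy)phenyl]-3,8-dimethoxychromen-4-one
Product: 20 5,7-dihydroxy-2-(4-hydroxyphenyl)-3,8-dimethoxychromen-4-one
Conditions: H2 (1 atm), 10% Pd/C, THF–MeOH (1:1), rt
Reagents that add atoms: none
Why: Catalytic hydrogenolysis of the three benzylic C–O bonds; the tetrasubstituted C2=C3 bond of the 3-methoxychromone, a vinylogous ester, should not be reduced at one atmosphere.

Step 10
Reactants: 20 5,7-dihydroxy-2-(4-hydroxyphenyl)-3,8-dimethoxychromen-4-one
Product: 22 5-hydroxy-2-(4-hydroxyphenyl)-3,8-dimethoxy-4-oxo-4H-chromen-7-yl 2,2-dimethylpropanoate, via potassium 7-phenoxide 21 (not isolated)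
Conditions: KOt-Bu (1.0 equiv), DMF, 0 °C; t-BuCOCl (1.0 equiv), 0 °C
Reagents that add atoms: pivaloyl chloride, CC(C)(C)C(=O)Cl
Why: Acidity-controlled O-acylation of a monophenoxide: one equivalent of base puts the charge on the 7-oxygen (the most acidic phenol, a vinylogous acid para to C4=O), while the 4'-OH stays protonated and the 5-OH is held in its hydrogen bond to the carbonyl.

Step 11
Reactants: 22 5-hydroxy-2-(4-hydroxyphenyl)-3,8-dimethoxy-4-oxo-4H-chromen-7-yl 2,2-dimethylpropanoate; 23 3-methylbut-2-en-1-ol (prenol)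
Product: 24 5-hydroxy-3,8-dimethoxy-2-{4-[(3-methylbut-2-en-1-yl)oxy]phenyl}-4-oxo-4H-chromen-7-yl 2,2-dimethylpropanoate
Conditions: 23 (1.3 equiv), PPh3 (1.4 equiv), DIAD (1.4 equiv), THF, 0 °C to rt
Reagents that add atoms: none
Why: Mitsunobu etherification, in which the 4'-phenol, the only acidic OH not tied up in a chelate, displaces the oxyphosphonium of the primary allylic alcohol by SN2 under near-neutral conditions that should allow neither acyl transfer from the hindered pivalate nor Claisen rearrangement.

Step 12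
Reactants: 24 5-hydroxy-3,8-dimethoxy-2-{4-[(3-methylbut-2-en-1-yl)oxy]phenyl}-4-oxo-4H-chromen-7-yl 2,2-dimethylpropanoate
Product: 25 5,7-dihydroxy-3,8-dimethoxy-2-{4-[(3-methylbut-2-en-1-yl)oxy]phenyl}-4H-chromen-4-one
Conditions: LiOH (2.5 equiv), THF–H2O (3:1), 0 °C to rt; AcOH to pH 6
Reagents that add atoms: none
Why: Saponification of an aryl ester with a good (7-phenoxide) leaving group; the prenyl ether, the methyl ethers and the chromone ring should be stable to cold dilute hydroxide and to the weakly acidic work-up.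

**Compound list**

1 | 2,4,6-trihydroxybenzaldehyde | O=Cc1c(O)cc(O)cc1O | starting material
2 | 2,4-bis(benzyloxy)-6-hydroxybenzaldehyde | O=Cc1c(O)cc(OCc2ccccc2)cc1OCc1ccccc1 | intermediate
3 | sodium 3,5-bis(benzyloxy)-2-formylphenolate | O=Cc1c([O-])cc(OCc2ccccc2)cc1OCc1ccccc1.[Na+] | intermediate
4 | 2,4-bis(benzyloxy)-6-(methoxymethoxy)benzaldehyde | COCOc1cc(OCc2ccccc2)cc(OCc2ccccc2)c1C=O | intermediate
5 | 2,4-bis(benzyloxy)-6-(methoxymethoxy)phenyl formate | COCOc1cc(OCc2ccccc2)cc(OCc2ccccc2)c1OC=O | intermediate
6 | 2,4-bis(benzyloxy)-6-(methoxymethoxy)phenol | COCOc1cc(OCc2ccccc2)cc(OCc2ccccc2)c1O | intermediate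
7 | 1,5-bis(benzyloxy)-2-methoxy-3-(methoxymethoxy)benzene | COCOc1cc(OCc2ccccc2)cc(OCc2ccccc2)c1OC | intermediate
8 | 3,5-bis(benzyloxy)-2-methoxyphenol | COc1c(O)cc(OCc2ccccc2)cc1OCc1ccccc1 | intermediate
9 | 4-(benzyloxy)benzoic acid | O=C(O)c1ccc(OCc2ccccc2)cc1 | starting material
10 | 4-(benzyloxy)benzoyl chloride | O=C(Cl)c1ccc(OCc2ccccc2)cc1 | intermediate
11 | ethyl methoxyacetate | CCOC(=O)COC | starting material
12 | lithium 1-ethoxy-2-methoxyethen-1-olate (lithium enolate of 11) | CCOC([O-])=COC.[Li+] | intermediate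
13 | lithium 1-[4-(benzyloxy)phenyl]-3-ethoxy-2-methoxy-3-oxoprop-1-en-1-olate (lithium enolate of 14) | CCOC(=O)C(OC)=C([O-])c1ccc(OCc2ccccc2)cc1.[Li+] | intermediate
14 | racemic ethyl 3-[4-(benzyloxy)phenyl]-2-methoxy-3-oxopropanoate | CCOC(=O)C(OC)C(=O)c1ccc(OCc2ccccc2)cc1 | intermediate
15 | 3-[4-(benzyloxy)phenyl]-2-methoxy-3-oxoprop-1-en-1-one (aroyl(methoxy)ketene) | COC(=C=O)C(=O)c1ccc(OCc2ccccc2)cc1 | intermediate
16 | racemic 3,5-bis(benzyloxy)-2-methoxyphenyl 3-[4-(benzyloxy)phenyl]-2-methoxy-3-oxopropanoate | COc1c(OC(=O)C(OC)C(=O)c2ccc(OCc3ccccc3)cc2)cc(OCc2ccccc2)cc1OCc1ccccc1 | intermediate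
17 | racemic 1-[4,6-bis(benzyloxy)-2-hydroxy-3-methoxyphenyl]-3-[4-(benzyloxy)phenyl]-2-methoxypropane-1,3-dione | COC(C(=O)c1ccc(OCc2ccccc2)cc1)C(=O)c1c(O)c(OC)c(OCc2ccccc2)cc1OCc1ccccc1 | intermediate
18 | 5,7-bis(benzyloxy)-2-[4-(benzyloxy)phenyl]-2-hydroxy-3,8-dimethoxychroman-4-one (mixture of diastereomers) | COC1C(=O)c2c(OCc3ccccc3)cc(OCc3ccccc3)c(OC)c2OC1(O)c1ccc(OCc2ccccc2)cc1 | intermediate
19 | 5,7-bis(benzyloxy)-2-[4-(benzyloxy)phenyl]-3,8-dimethoxychromen-4-one | COc1c(-c2ccc(OCc3ccccc3)cc2)oc2c(OC)c(OCc3ccccc3)cc(OCc3ccccc3)c2c1=O | intermediate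
20 | 5,7-dihydroxy-2-(4-hydroxyphenyl)-3,8-dimethoxychromen-4-one | COc1c(-c2ccc(O)cc2)oc2c(OC)c(O)cc(O)c2c1=O | intermediate
21 | potassium 5-hydroxy-2-(4-hydroxyphenyl)-3,8-dimethoxy-4-oxo-4H-chromen-7-olate | COc1c(-c2ccc(O)cc2)oc2c(OC)c([O-])cc(O)c2c1=O.[K+] | intermediate
22 | 5-hydroxy-2-(4-hydroxyphenyl)-3,8-dimethoxy-4-oxo-4H-chromen-7-yl 2,2-dimethylpropanoate | COc1c(-c2ccc(O)cc2)oc2c(OC)c(OC(=O)C(C)(C)C)cc(O)c2c1=O | intermediate
23 | 3-methylbut-2-en-1-ol (prenol) | CC(C)=CCO | starting material
24 | 5-hydroxy-3,8-dimethoxy-2-{4-[(3-methylbut-2-en-1-yl)oxy]phenyl}-4-oxo-4H-chromen-7-yl 2,2-dimethylpropanoate | COc1c(-c2ccc(OCC=C(C)C)cc2)oc2c(OC)c(OC(=O)C(C)(C)C)cc(O)c2c1=O | intermediate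
25 | 5,7-dihydroxy-3,8-dimethoxy-2-{4-[(3-methylbut-2-en-1-yl)oxy]phenyl}-4H-chromen-4-one (5,7-dihydroxy-3,8-dimethoxy-4'-prenyloxyflavone) | COc1c(-c2ccc(OCC=C(C)C)cc2)oc2c(OC)c(O)cc(O)c2c1=O | target

**Step count**

Total: 12 steps. Longest linear sequence: 10 steps (steps 1–5, then 8–12); the ketoester branch (steps 6–7) joins at step 8.

**Steps most likely to fail**

1. Step 8 (annulation). The ketoester may be lost by hydrolysis with the released water and decarboxylation before it acylates. C-acylation may go to the para carbon between the two benzyloxy groups, which cannot cyclise. The reaction may also stall at O-acylation. Fallback: the same two bonds are made stepwise, setting out from 7 and 10.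
   - Ortho-lithiation of 7 (n-BuLi, TMEDA, THF, −78 to −20 °C), directed by the methoxymethoxy group with help from the neighbouring benzyloxy group, should give [4,6-bis(benzyloxy)-3-methoxy-2-(methoxymethoxy)phenyl]lithium F1.
   - Acylation of F1 with N,2-dimethoxy-N-methylacetamide gives 1-[4,6-bis(benzyloxy)-3-methoxy-2-(methoxymethoxy)phenyl]-2-methoxyethan-1-one F2.
   - HCl in MeOH unmasks the phenol to 1-[4,6-bis(benzyloxy)-2-hydroxy-3-methoxyphenyl]-2-methoxyethan-1-one F3.
   - O-aroylation with 10 (pyridine, DMAP, CH2Cl2) gives 3,5-bis(benzyloxy)-2-methoxy-6-(methoxyacetyl)phenyl 4-(benzyloxy)benzoate F4.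
   - Baker–Venkataraman rearrangement (LiN(SiMe3)2, THF, −78 °C to rt) gives diketone 17, here isolated. Acid-catalysed cyclodehydration (p-TsOH, toluene, 80 °C) returns to the route at 19.

2. Step 10 (7-O-pivaloylation). Proton exchange during the acylation may lead to reaction at the 4'-oxygen or to double acylation, and the 8-methoxy group slows attack at O7. Fallback: setting out from 20, the order of reactivity is reversed by working with the dianion. KOt-Bu (2.05 equiv) in DMF at 0 °C should give dipotassium 5-hydroxy-3,8-dimethoxy-4-oxo-2-(4-oxidophenyl)-4H-chromen-7-olate F5. Its 4'-phenoxide is less delocalised and unhindered, so it is the more nucleophilic site and should take up one equivalent of prenyl bromide (DMF, −20 °C) in preference to O7. Weakly acidic work-up then gives the target directly, so the fallback returns at 25 and steps 10–12 are not needed.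

3. Step 1 (partial benzylation). Statistical under- and over-alkylation may leave a mixture that is hard to separate. Fallback: setting out from 1, exhaustive benzylation (BnBr 3.5 equiv, K2CO3, DMF, 60 °C) gives 2,4,6-tris(benzyloxy)benzaldehyde F6. Chelation-controlled cleavage of one benzyl ether ortho to the formyl group (MgBr2·OEt2, toluene–Et2O, reflux) returns to the route at 2.

**Further compounds**

F1 | step 8 | [4,6-bis(benzyloxy)-3-methoxy-2-(methoxymethoxy)phenyl]lithium | [Li]c1c(OCOC)c(OC)c(OCc2ccccc2)cc1OCc1ccccc1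
F2 | step 8 | 1-[4,6-bis(benzyloxy)-3-methoxy-2-(methoxymethoxy)phenyl]-2-methoxyethan-1-one | COCC(=O)c1c(OCOC)c(OC)c(OCc2ccccc2)cc1OCc1ccccc1
F3 | step 8 | 1-[4,6-bis(benzyloxy)-2-hydroxy-3-methoxyphenyl]-2-methoxyethan-1-one | COCC(=O)c1c(O)c(OC)c(OCc2ccccc2)cc1OCc1ccccc1
F4 | step 8 | 3,5-bis(benzyloxy)-2-methoxy-6-(methoxyacetyl)phenyl 4-(benzyloxy)benzoate | COCC(=O)c1c(OC(=O)c2ccc(OCc3ccccc3)cc2)c(OC)c(OCc2ccccc2)cc1OCc1ccccc1
F5 | step 10 | dipotassium 5-hydroxy-3,8-dimethoxy-4-oxo-2-(4-oxidophenyl)-4H-chromen-7-olate | COc1c(-c2ccc([O-])cc2)oc2c(OC)c([O-])cc(O)c2c1=O.[K+].[K+]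
F6 | step 1 | 2,4,6-tris(benzyloxy)benzaldehyde | O=Cc1c(OCc2ccccc2)cc(OCc2ccccc2)cc1OCc1ccccc1
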